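**Plan**

1. Retrosynthesis: the ring C acid is masked as a tert-butyl ester. The two phenolic C2–O bonds of rings B and C are cut last, in one operation. Then the B–C and A–B ester C(acyl)–O bonds are cut, and finally the ring A C6–CH3 bond, back to 2,4,5-trimethoxybenzoic acid.
2. Forward: ring A acid by ortho-lithiation and methylation; acylation of benzyl 4-hydroxy-2-methylbenzoate (A–B); hydrogenolysis; carbodiimide coupling with tert-butyl 4-hydroxy-2-methylbenzoate (A–B–C); twofold ester-directed borylation–oxidation; acidolysis. All three benzene rings are bought and no ring is formed.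
3. Enabling feature: in rings B and C the C6 methyl occupies one side of the benzoate carbon C1, so C2–H is the only hydrogen ortho to each carbonyl and is exactly where the hydroxyls belong. Ring A (C2 OMe, C6 CH3) has no ortho hydrogen.
4. Stereochemistry: the target has no stereocentre, stereogenic axis or configured double bond, so nothing has to be set.

Key step: step 7

Remark: in every ring C1 is the carbon that bears the carbonyl group; ring A is the trimethoxy ring and ring C carries the free acid.

**Step 1**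
Reactants: 1 2,4,5-trimethoxybenzoic acid
Product: 3 2,4,5-trimethoxy-6-methylbenzoic acid (ring A acid), via lithium 6-lithio-2,4,5-trimethoxybenzoate 2 (not isolated)
Conditions: s-BuLi (2.2 equiv), TMEDA, THF, −78 °C; MeI, −78 °C to rt; aq HCl
Reagents that add atoms: iodomethane, CI
Why: Carboxylate-directed ortho-metalation, in which s-BuLi/TMEDA held by the CO2Li group removes the only hydrogen ortho to it (C6–H, also acidified by the C5 methoxyl) and the aryllithium is then methylated by MeI in an SN2 step.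

**Step 2**
Reactants: 4 4-hydroxy-2-methylbenzoic acid
Product: 5 benzyl 4-hydroxy-2-methylbenzoate
Conditions: BnBr, KHCO3, DMF, 40 °C
Reagents that add atoms: benzyl bromide, BrCc1ccccc1
Why: Carboxylate O-alkylation (SN2), selective because KHCO3 ionises the acid but not the phenol.

**Step 3**
Reactants: 4 4-hydroxy-2-methylbenzoic acid
Product: 6 tert-butyl 4-hydroxy-2-methylbenzoate
Conditions: Me2NCH(Ot-Bu)2, toluene, 80 °C
Reagents that add atoms: N,N-dimethylformamide di-tert-butyl acetal, CN(C)C(OC(C)(C)C)OC(C)(C)C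
Why: Formamide-acetal esterification, in which the carboxylic acid protonates the acetal and its carboxylate takes up the tert-butyl group while the far less acidic phenol should stay free.

**Step 4**
Reactants: 3 2,4,5-trimethoxy-6-methylbenzoic acid; 5 benzyl 4-hydroxy-2-methylbenzoate
Product: 8 benzyl 2-methyl-4-[(2,4,5-trimethoxy-6-methylbenzoyl)oxy]benzoate, via 2,4,5-trimethoxy-6-methylbenzoyl chloride 7 (not isolated)
Conditions: (COCl)2, DMF (cat.), CH2Cl2, 0 °C to rt, evaporate; then 5, Et3N, DMAP, CH2Cl2, 0 °C to rt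
Reagents that add atoms: none
Why: Acyl chloride formation (Vilsmeier-type activation by oxalyl chloride/DMF) followed by DMAP-catalysed acylation of the phenol, where the acylpyridinium route should overcome the two ortho substituents of ring A and the benzyl ester is inert.

**Step 5**
Reactants: 8 benzyl 2-methyl-4-[(2,4,5-trimethoxy-6-methylbenzoyl)oxy]benzoate
Product: 9 2-methyl-4-[(2,4,5-trimethoxy-6-methylbenzoyl)oxy]benzoic acid
Conditions: H2 (1 atm), 10% Pd/C, EtOAc, rt
Reagents that add atoms: none
Why: Hydrogenolysis of the benzylic C–O bond over Pd/C, which leaves the aryl ester, the aryl methyl ethers and the arenes unreduced.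

**Step 6**
Reactants: 9 2-methyl-4-[(2,4,5-trimethoxy-6-methylbenzoyl)oxy]benzoic acid; 6 tert-butyl 4-hydroxy-2-methylbenzoate
Product: 10 tert-butyl 2-methyl-4-({2-methyl-4-[(2,4,5-trimethoxy-6-methylbenzoyl)oxy]benzoyl}oxy)benzoate
Conditions: DCC, DMAP (cat.), CH2Cl2, 0 °C to rt
Reagents that add atoms: none
Why: Steglich esterification, in which DCC converts the mono-ortho-substituted acid into an O-acylisourea and DMAP relays the acyl group to the phenol, while the existing ring A ester is shielded from acyl exchange by its two ortho substituents.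

**Step 7**
Reactants: 10 tert-butyl 2-methyl-4-({2-methyl-4-[(2,4,5-trimethoxy-6-methylbenzoyl)oxy]benzoyl}oxy)benzoate; 11 bis(pinacolato)diboron
Product: 13 tert-butyl 2-hydroxy-6-methyl-4-({2-hydroxy-6-methyl-4-[(2,4,5-trimethoxy-6-methylbenzoyl)oxy]benzoyl}oxy)benzoate, via bis(pinacolboronate) 12 (not isolated)
Conditions: [Ir(OMe)(cod)]2 (5 mol%), P[3,5-(CF3)2C6H3]3 (20 mol%), B2pin2 (3 equiv), octane, 80 °C; evaporate; Oxone (2KHSO5·KHSO4·K2SO4), acetone–H2O, rt, 15 min
Reagents that add atoms: potassium peroxymonosulfate, [K+].[O-]S(=O)(=O)OO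
Why: The electron-poor phosphine leaves the iridium boryl catalyst with a free coordination site, so each benzoate carbonyl oxygen binds the metal and steers C–H cleavage to the adjacent ortho position through a five-membered chelate, after which C–B reductive elimination gives the arylboronate. Peroxymonosulfate then adds to boron and the aryl group shifts from boron to oxygen, so each C–B bond becomes a C–O bond at the same carbon. The closest known reaction type is the iridium-catalysed ester-directed ortho C–H borylation of benzoate esters, combined with the one-pot borylation–oxidation of arenes to phenols. No ring is closed and no stereocentre is created. The step needs C2 over C3 and C5 in rings B and C and no reaction in ring A: the C6 methyl leaves each carbonyl a single ortho hydrogen, C5–H is flanked by the acyloxy group and the methyl, C3–H is blocked once C2 carries boron, and the only hydrogen of ring A lies between two methoxyls and is not ortho to a carbonyl. The brief acidic oxidation should spare the two aryl esters and the tert-butyl ester.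

**Step 8**
Reactants: 13 tert-butyl 2-hydroxy-6-methyl-4-({2-hydroxy-6-methyl-4-[(2,4,5-trimethoxy-6-methylbenzoyl)oxy]benzoyl}oxy)benzoate
Product: 14 2-hydroxy-6-methyl-4-({2-hydroxy-6-methyl-4-[(2,4,5-trimethoxy-6-methylbenzoyl)oxy]benzoyl}oxy)benzoic acid (target)
Conditions: TFA–CH2Cl2 (1:4), 0 °C to rt
Reagents that add atoms: none
Why: Acidolysis of the tert-butyl ester (AAL1, the tert-butyl cation leaving as isobutene), under which aryl esters, phenols and aryl methyl ethers are stable at room temperature.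

**Compound list**

1 | 2,4,5-trimethoxybenzoic acid | COc1cc(OC)c(C(=O)O)cc1OC | starting material
2 | lithium 6-lithio-2,4,5-trimethoxybenzoate | COc1cc(OC)c(C(=O)O[Li])c([Li])c1OC | intermediate (not isolated)
3 | 2,4,5-trimethoxy-6-methylbenzoic acid (= 3,4,6-trimethoxy-2-methylbenzoic acid) | COc1cc(OC)c(C(=O)O)c(C)c1OC | intermediate
4 | 4-hydroxy-2-methylbenzoic acid | Cc1cc(O)ccc1C(=O)O | starting material
5 | benzyl 4-hydroxy-2-methylbenzoate | Cc1cc(O)ccc1C(=O)OCc1ccccc1 | intermediate
6 | tert-butyl 4-hydroxy-2-methylbenzoate | Cc1cc(O)ccc1C(=O)OC(C)(C)C | intermediate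
7 | 2,4,5-trimethoxy-6-methylbenzoyl chloride | COc1cc(OC)c(C(=O)Cl)c(C)c1OC | intermediate (not isolated)
8 | benzyl 2-methyl-4-[(2,4,5-trimethoxy-6-methylbenzoyl)oxy]benzoate | COc1cc(OC)c(C(=O)Oc2ccc(C(=O)OCc3ccccc3)c(C)c2)c(C)c1OC | intermediate
9 | 2-methyl-4-[(2,4,5-trimethoxy-6-methylbenzoyl)oxy]benzoic acid | COc1cc(OC)c(C(=O)Oc2ccc(C(=O)O)c(C)c2)c(C)c1OC | intermediate
10 | tert-butyl 2-methyl-4-({2-methyl-4-[(2,4,5-trimethoxy-6-methylbenzoyl)oxy]benzoyl}oxy)benzoate | COc1cc(OC)c(C(=O)Oc2ccc(C(=O)Oc3ccc(C(=O)OC(C)(C)C)c(C)c3)c(C)c2)c(C)c1OC | intermediate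
11 | bis(pinacolato)diboron | CC1(C)OB(B2OC(C)(C)C(C)(C)O2)OC1(C)C | starting material
12 | bis(pinacolboronate): tert-butyl 2-methyl-6-(4,4,5,5-tetramethyl-1,3,2-dioxaborolan-2-yl)-4-({2-methyl-6-(4,4,5,5-tetramethyl-1,3,2-dioxaborolan-2-yl)-4-[(2,4,5-trimethoxy-6-methylbenzoyl)oxy]benzoyl}oxy)benzoate | COc1cc(OC)c(C(=O)Oc2cc(C)c(C(=O)Oc3cc(C)c(C(=O)OC(C)(C)C)c(B4OC(C)(C)C(C)(C)O4)c3)c(B5OC(C)(C)C(C)(C)O5)c2)c(C)c1OC | intermediate (not isolated)
13 | tert-butyl 2-hydroxy-6-methyl-4-({2-hydroxy-6-methyl-4-[(2,4,5-trimethoxy-6-methylbenzoyl)oxy]benzoyl}oxy)benzoate | COc1cc(OC)c(C(=O)Oc2cc(C)c(C(=O)Oc3cc(C)c(C(=O)OC(C)(C)C)c(O)c3)c(O)c2)c(C)c1OC | intermediate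
14 | 2-hydroxy-6-methyl-4-({2-hydroxy-6-methyl-4-[(2,4,5-trimethoxy-6-methylbenzoyl)oxy]benzoyl}oxy)benzoic acid | COc1cc(OC)c(C(=O)Oc2cc(C)c(C(=O)Oc3cc(C)c(C(=O)O)c(O)c3)c(O)c2)c(C)c1OC | target

**Step count and risks**

Total steps: 8. Longest linear sequence: 6 (steps 1, 4, 5, 6, 7, 8).

Steps most likely to fail:

1. Step 7. The aryl ester carbonyl of ring B is a weaker donor than an alkyl ester, so chelation-directed borylation may stall after ring C alone has reacted. Borylation may also leak to C3 through undirected activation or through the six-membered chelate from the aryloxy side. Fallback (classical depside assembly with both C2 oxygens bought in; sets out from 3, returns at 14): commercial orsellinic acid (2,4-dihydroxy-6-methylbenzoic acid, Cc1cc(O)cc(O)c1C(=O)O) is benzylated at the carboxyl (BnBr, KHCO3, DMF) to benzyl 2,4-dihydroxy-6-methylbenzoate F1. Acid 3 is condensed with F1 at the free 4-hydroxyl (trifluoroacetic anhydride, toluene, rt; the 2-hydroxyl is held in a hydrogen bond to the ester carbonyl) to give benzyl 2-hydroxy-6-methyl-4-[(2,4,5-trimethoxy-6-methylbenzoyl)oxy]benzoate F2. Hydrogenolysis (H2, Pd/C, EtOAc) gives 2-hydroxy-6-methyl-4-[(2,4,5-trimethoxy-6-methylbenzoyl)oxy]benzoic acid F3. A second trifluoroacetic anhydride condensation of F3 with F1 gives the benzyl ester of the target F4, and a final hydrogenolysis gives 14.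

2. Step 1. Lithiation may divert to C3 between the C2 and C4 methoxyls, s-BuLi may displace the C2 methoxyl if the temperature rises, and the new benzylic methyl may be lithiated and methylated a second time. Fallback (sets out from 1, returns at 3, no new compound): carboxylate-directed C–H methylation with divalent palladium, using Pd(OAc)2 (cat.), MeB(OH)2, Ag2CO3, benzoquinone, K2HPO4, t-BuOH, 100 °C. Cyclopalladation through the carboxylate can reach only C6–H, and no carbanion is formed.

3. Step 8. The freed 2-hydroxy-6-methylbenzoic acid may decarboxylate by ipso-protonation in strong acid, and the tert-butyl cation may be captured by the activated rings. Fallback (a hydrogenolysable ester that the borylation cannot touch; sets out from 9, with 4 as the source of the new ring C ester, returns at 14): 4 is esterified with 2,4,6-trimethylbenzyl chloride (Cc1cc(C)c(CCl)c(C)c1; KHCO3, DMF) to 2,4,6-trimethylbenzyl 4-hydroxy-2-methylbenzoate F5. DCC/DMAP coupling of 9 with F5 gives the dideoxy tridepside 2,4,6-trimethylbenzyl ester F6. The borylation–oxidation of step 7, through the bis(pinacolboronate) of the 2,4,6-trimethylbenzyl ester F7, gives the dihydroxy tridepside 2,4,6-trimethylbenzyl ester F8. The two hydrogens of the mesityl ring are each flanked by two methyls and should stay unborylated, which a plain benzyl ester would not allow. Hydrogenolysis (H2, Pd/C, EtOAc) then frees 14 under neutral conditions.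

**Further compounds**

F1 | step 7 | benzyl 2,4-dihydroxy-6-methylbenzoate | Cc1cc(O)cc(O)c1C(=O)OCc1ccccc1
F2 | step 7 | benzyl 2-hydroxy-6-methyl-4-[(2,4,5-trimethoxy-6-methylbenzoyl)oxy]benzoate | COc1cc(OC)c(C(=O)Oc2cc(C)c(C(=O)OCc3ccccc3)c(O)c2)c(C)c1OC
F3 | step 7 | 2-hydroxy-6-methyl-4-[(2,4,5-trimethoxy-6-methylbenzoyl)oxy]benzoic acid | COc1cc(OC)c(C(=O)Oc2cc(C)c(C(=O)O)c(O)c2)c(C)c1OC
F4 | step 7 | benzyl 2-hydroxy-6-methyl-4-({2-hydroxy-6-methyl-4-[(2,4,5-trimethoxy-6-methylbenzoyl)oxy]benzoyl}oxy)benzoate | COc1cc(OC)c(C(=O)Oc2cc(C)c(C(=O)Oc3cc(C)c(C(=O)OCc4ccccc4)c(O)c3)c(O)c2)c(C)c1OC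
F0 | step 1 | none | none
F5 | step 8 | 2,4,6-trimethylbenzyl 4-hydroxy-2-methylbenzoate | Cc1cc(O)ccc1C(=O)OCc1c(C)cc(C)cc1C
F6 | step 8 | 2,4,6-trimethylbenzyl 2-methyl-4-({2-methyl-4-[(2,4,5-trimethoxy-6-methylbenzoyl)oxy]benzoyl}oxy)benzoate | COc1cc(OC)c(C(=O)Oc2ccc(C(=O)Oc3ccc(C(=O)OCc4c(C)cc(C)cc4C)c(C)c3)c(C)c2)c(C)c1OC
F7 | step 8 | 2,4,6-trimethylbenzyl 2-methyl-6-(4,4,5,5-tetramethyl-1,3,2-dioxaborolan-2-yl)-4-({2-methyl-6-(4,4,5,5-tetramethyl-1,3,2-dioxaborolan-2-yl)-4-[(2,4,5-trimethoxy-6-methylbenzoyl)oxy]benzoyl}oxy)benzoate | COc1cc(OC)c(C(=O)Oc2cc(C)c(C(=O)Oc3cc(C)c(C(=O)OCc4c(C)cc(C)cc4C)c(B5OC(C)(C)C(C)(C)O5)c3)c(B6OC(C)(C)C(C)(C)O6)c2)c(C)c1OC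
F8 | step 8 | 2,4,6-trimethylbenzyl 2-hydroxy-6-methyl-4-({2-hydroxy-6-methyl-4-[(2,4,5-trimethoxy-6-methylbenzoyl)oxy]benzoyl}oxy)benzoate | COc1cc(OC)c(C(=O)Oc2cc(C)c(C(=O)Oc3cc(C)c(C(=O)OCc4c(C)cc(C)cc4C)c(O)c3)c(O)c2)c(C)c1OC
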